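**Retrosynthetic overview**
1. The C11 methylene comes from a ketone in the last step. C3-OH and C9-OH come from a 3,9-diketone, and 6-Cl with the C5(16) methylene come from ene-type chlorination of a C5(Me)=C6 alkene.
2. The ten-membered carbocycle (and the oxocane) comes from ozonolysis of a C3=C9 bond shared by a five- and an oxa-bridged seven-membered ring (5 + 7 → 10).
3. The γ-lactone comes from attack of the C19 tert-butyl ester on activated C7-OH with inversion.
4. Key step: a one-pot furan-to-pyranone ring expansion and oxidopyrylium [5+2] cycloaddition with a ring A-fused β-chlorocyclopentenone, followed by loss of HCl. This brings together 19 of the 20 skeletal carbons.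
5. Ring order: ring A (Diels–Alder), then cyclopentanedione (Claisen), then pyranone and oxa-bridged cycloheptene (key step), then lactone, then ten-membered ring.

Assumption: briarane numbering is used (C1 quaternary carbon, C15 its methyl, C10 ring-fusion CH, C4–O–C8 ether, C19 lactone carbonyl). β means the face of Me-15.

**Step 1**
Reactants: 1 3-methylfuran
Product: 2 4-methylfuran-2-carbaldehyde
Conditions: LiTMP (from 2,2,6,6-tetramethylpiperidine, n-BuLi), THF, −78 °C; DMF; then H2O
Reagents that add atoms: N,N-dimethylformamide CN(C)C=O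
Why: In this kinetic α-lithiation and formylation the hindered amide base removes the α-proton remote from the methyl group (as with 3-methylthiophene), DMF delivers C8, and no stereocentre is formed.

**Step 2**
Reactants: 2 4-methylfuran-2-carbaldehyde, 3 tert-butyl propanoate
Product: 4 tert-butyl 3-hydroxy-2-methyl-3-(4-methylfuran-2-yl)propanoate (racemic syn/anti mixture)
Conditions: LDA, THF, −78 °C; then H2O
Reagents that add atoms: none
Why: This lithium enolate aldol addition needs no stereocontrol, because C8 is flattened in step 11 and C17 is equilibrated in step 13.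

**Step 3**
Reactants: 5 butane-2,3-dione, 6 ethyl (triphenylphosphoranylidene)acetate
Product: 7 ethyl (E)-3-methyl-4-oxopent-2-enoate
Conditions: CH2Cl2, 0 °C → rt
Reagents that add atoms: none
Why: Wittig mono-olefination of the symmetrical diketone with a stabilised ylide gives the E-alkene, with the acetyl and ester groups trans.

**Step 4**
Reactants: 8 (E)-but-2-enal
Product: 9 (E)-1-(tert-butyldimethylsilyloxy)buta-1,3-diene
Conditions: TBSOTf, Et3N, Et2O, 0 °C
Reagents that add atoms: tert-butyldimethylsilyl triflate CC(C)(C)[Si](C)(C)OS(=O)(=O)C(F)(F)F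
Why: Soft γ-deprotonation with O-silylation (dienol silyl ether formation) gives the E-1-oxygenated diene.

**Step 5**
Reactants: 7 ethyl (E)-3-methyl-4-oxopent-2-enoate, 9 (E)-1-(tert-butyldimethylsilyloxy)buta-1,3-diene
Product: 10 ring A keto ester: ethyl 2-acetyl-2-methyl-3-(TBSO)cyclohex-4-ene-1-carboxylate (Me-15 β, H-10 α, 14-OTBS α)
Conditions: 3,3-diphenyl-1-(2-methylphenyl)tetrahydropyrrolo[1,2-c][1,3,2]oxazaborole·HNTf2 (10 mol%; the antipode that gives the 14S keto ester), CH2Cl2, −78 → −40 °C
Reagents that add atoms: none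
Why: In this catalytic enantioselective Diels–Alder reaction the catalyst-bound acetyl group directs "ortho" regiochemistry (C14–C1, C11–C10) and sits endo, so 14-OTBS is cis to acetyl and trans to Me-15, while the E-dienophile places acetyl and ester trans and the catalyst sets the absolute configuration of C1, C10 and C14.

**Step 6**
Reactants: 10 ring A keto ester
Product: 11 C11 enone: ethyl 2-acetyl-2-methyl-3-(TBSO)-6-oxocyclohex-4-ene-1-carboxylate
Conditions: Rh2(cap)4 (dirhodium tetracaprolactamate, 1 mol%), t-BuOOH, K2CO3, CH2Cl2, rt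
Reagents that add atoms: tert-butyl hydroperoxide CC(C)(C)OO
Why: In this allylic C–H oxidation C11 is the only allylic CH2 and the C13 end of the allyl radical is screened by the adjacent silyl ether, so the carbonyl forms at C11, and C10 keeps its more stable equatorial (trans) ester.

**Step 7**
Reactants: 11 C11 enone
Product: 12 saturated C11 ketone (β-keto ester)
Conditions: H2 (1 atm), Pd/C, EtOAc, rt
Reagents that add atoms: none
Why: Heterogeneous hydrogenation removes the disubstituted enone C=C and forms no new stereocentre.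

**Step 8**
Reactants: 12 saturated C11 ketone
Product: 13 C11 ethylene ketal
Conditions: (TMSOCH2)2, TMSOTf (5 mol%), CH2Cl2, −78 °C
Reagents that add atoms: 1,2-bis(trimethylsilyloxy)ethane C[Si](C)(C)OCCO[Si](C)(C)C
Why: Noyori ketalisation masks only the unhindered ring ketone and leaves the neopentyl methyl ketone and the silyl ether untouched.

**Step 9**
Reactants: 13 C11 ethylene ketal
Product: 14 trans-hydrindane-1,3-dione (C2 and C9 ketones, C3 methylene)
Conditions: KOt-Bu, THF, 0 °C; then AcOH
Reagents that add atoms: none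
Why: In this intramolecular Claisen (Dieckmann-type) condensation the methyl ketone enolate (C3) attacks the C9 ester, and the product is held as its stabilised enolate, which also protects C10 from epimerisation.

**Step 10**
Reactants: 14 trans-hydrindane-1,3-dione
Product: 15 β-chloro-enone (C9–Cl, C3=C9, C2 ketone)
Conditions: PPh3, CCl4, MeCN, 40 °C
Reagents that add atoms: carbon tetrachloride ClC(Cl)(Cl)Cl
Why: Appel-type deoxychlorination of the vinylogous acid occurs at the C9 oxygen and carbon because the C2 carbonyl is neopentyl.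

**Step 11 (key step)**
Reactants: 4 tert-butyl 3-hydroxy-2-methyl-3-(4-methylfuran-2-yl)propanoate, 15 β-chloro-enone
Product: 20 oxa-bridged bis-enone (C2 and C7 ketones; C3=C9 and C5=C6 alkenes; C4–O–C8 bridge), via hydroxypyranone 16 (not isolated), via acetoxypyranone 17 (not isolated), via oxidopyrylium ylide 18 (not isolated), via chloro cycloadduct 19 (not isolated)
Conditions: mCPBA, CH2Cl2, 0 °C; then Ac2O, i-Pr2NEt, DMAP (5 mol%), 0 °C; then 15, MeCN, 60 °C
Reagents that add atoms: 3-chloroperbenzoic acid O=C(OO)c1cccc(Cl)c1; acetic anhydride CC(=O)OC(C)=O (acetyl only in 17)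
Why: Proposed new method: peracid expands the furan to the 6-hydroxypyranone (Achmatowicz rearrangement), acetylation and amine-induced loss of AcOH give the 3-oxidopyrylium ylide, its nucleophilic C8 bonds to the electrophilic β-carbon C9 while C3 closes onto electrophilic C4 ([5+2] cycloaddition with the polarity-matched regiochemistry of enones), and E1cB loss of HCl makes 15 a cyclopentynone equivalent, so the six-membered oxacycle and the oxa-bridged seven-membered carbocycle both form in this operation; the dipole adds exo (only its bridging oxygen lies over the hydrindane) and on the α-face, because in the β-exo mode that oxygen collides with Me-15, which sets C4 and C8 relative to C1; the closest known reaction types are intermolecular oxidopyrylium–cyclopentenone cycloadditions and β-halo-enones used as alkyne surrogates in dipolar cycloadditions.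

**Step 12**
Reactants: 20 oxa-bridged bis-enone
Product: 21 bis-allylic diol (2β-OH as in the target; 7-OH endo, i.e. 7-epi)
Conditions: NaBH4, CeCl3·7H2O, MeOH, −78 → −20 °C
Reagents that add atoms: none
Why: In this Luche 1,2-reduction C2=O is attacked from the α-face opposite Me-15 (as in 17-keto steroids), and C7=O is attacked from the exo face next to the bridging oxygen, which gives the endo alcohol needed for the inversion in step 13.

**Step 13**
Reactants: 21 bis-allylic diol
Product: 24 cis-fused γ-lactone alcohol (O7 exo, 17R, free 2β-OH), via bis(trifluoroacetate) 22 (not isolated), via lactone trifluoroacetate 23 (not isolated)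
Conditions: (CF3CO)2O, 2,6-lutidine, CH2Cl2, −40 → 0 °C; then MeOH, DBU, rt
Reagents that add atoms: trifluoroacetic anhydride O=C(OC(=O)C(F)(F)F)C(F)(F)F (atoms only in 22 and 23)
Why: In this anchimerically assisted SN2-type lactonisation the tert-butyl ester carbonyl displaces the allylic C7 trifluoroacetate from the exo face (five-membered transition state, inversion, loss of isobutene), the unassisted C2 ester is merely methanolysed, and DBU equilibrates C17 to the epimer with Me-18 anti to C9.

**Step 14**
Reactants: 24 cis-fused γ-lactone alcohol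
Product: 25 ten-membered 3,9-diketone (11-oxabicyclo[5.3.1]undecane core)
Conditions: O3 (1 equiv, Sudan Red 7B endpoint), CH2Cl2–MeOH, −78 °C; then Me2S
Reagents that add atoms: ozone [O-][O+]=O
Why: This chemoselective ozonolysis cleaves the strained, tetrasubstituted, norbornene-like C3=C9 alkene before the trisubstituted C5=C6 alkene (deactivated by allylic lactone and ether oxygens), and cutting the shared bond merges the five- and seven-membered rings without touching a stereocentre.

**Step 15**
Reactants: 25 ten-membered 3,9-diketone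
Product: 26 6-chloro-5(16)-ene diketone
Conditions: NCS, PhSeCl (10 mol%), MeCN, rt
Reagents that add atoms: N-chlorosuccinimide O=C1CCC(=O)N1Cl
Why: This selenium-catalysed ene-type allylic chlorination puts chlorine on C6 and moves the alkene to C5=C16 (C4–H is a bridgehead hydrogen), and attack on the convex face opposite the five-carbon bridge places 6-Cl cis to O7.

**Step 16**
Reactants: 26 6-chloro-5(16)-ene diketone
Product: 27 2,3,9-triol
Conditions: NaBH4, MeOH–CH2Cl2, −40 → 0 °C
Reagents that add atoms: none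
Why: Borohydride attacks both medium-ring ketones from the periphery, and because the C3 and C9 carbonyl dipoles lie antiparallel the two new C–O bonds end on opposite ring faces (3S threo to 2-OH, and 9S), while the lactone and the allylic chloride are inert.

**Step 17**
Reactants: 27 2,3,9-triol
Product: 28 C11 ketone 2,3,9,14-tetraol
Conditions: 48% aq HF, MeCN, 0 °C → rt
Reagents that add atoms: water O
Why: Acidic fluoride removes the silyl ether and hydrolyses the dioxolane in one operation without affecting any stereocentre.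

**Step 18**
Reactants: 28 C11 ketone 2,3,9,14-tetraol
Product: 31 9,14-diacetate 2,3-diol C11 ketone, via phenylboronate 29 (not isolated), via diacetate phenylboronate 30 (not isolated)
Conditions: PhB(OH)2, 4 Å MS, toluene, rt; then Ac2O, Et3N, DMAP, 40 °C; then pinacol, rt
Reagents that add atoms: phenylboronic acid OB(O)c1ccccc1 (atoms only in 29 and 30); acetic anhydride CC(=O)OC(C)=O
Why: Only the vicinal 2,3-diol can form a five-membered cyclic boronate, so this transient protection lets acetylation reach just O9 and O14 before transesterification with pinacol frees the diol.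

**Step 19**
Reactants: 31 9,14-diacetate 2,3-diol C11 ketone
Product: 32 CNP0176535.1 (1S,2R,3S,4R,6S,7R,8R,9S,10S,14S,17R)
Conditions: CH2Br2, Zn, TiCl4, THF–CH2Cl2, 0 °C → rt (excess reagent)
Reagents that add atoms: dibromomethane BrCBr
Why: The non-basic gem-dimetallic reagent of the Takai–Lombardo methylenation converts only the ketone, which avoids E1cB loss of the β-acetoxy group and epimerisation at C10 and spares the esters, the lactone and the free hydroxyls.

**Compound list**
1 | 3-methylfuran | Cc1ccoc1 | starting material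
2 | 4-methylfuran-2-carbaldehyde | Cc1coc(C=O)c1 | intermediate
3 | tert-butyl propanoate | CCC(=O)OC(C)(C)C | starting material
4 | tert-butyl 3-hydroxy-2-methyl-3-(4-methylfuran-2-yl)propanoate (racemic mixture) | CC(C(O)c1cc(C)co1)C(=O)OC(C)(C)C | intermediate
5 | butane-2,3-dione | CC(=O)C(C)=O | starting material
6 | ethyl (triphenylphosphoranylidene)acetate | CCOC(=O)C=P(c1ccccc1)(c1ccccc1)c1ccccc1 | starting material
7 | ethyl (E)-3-methyl-4-oxopent-2-enoate | CCOC(=O)/C=C(\C)C(C)=O | intermediate
8 | (E)-but-2-enal | C/C=C/C=O | starting material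
9 | (E)-1-(tert-butyldimethylsilyloxy)buta-1,3-diene | C=C/C=C/O[Si](C)(C)C(C)(C)C | intermediate
10 | ring A keto ester (Diels–Alder adduct) | C1C=C[C@H](O[Si](C)(C)C(C)(C)C)[C@@](C(C)=O)(C)[C@H]1C(=O)OCC | intermediate
11 | C11 enone | O=C1C=C[C@H](O[Si](C)(C)C(C)(C)C)[C@@](C(C)=O)(C)[C@H]1C(=O)OCC | intermediate
12 | saturated C11 ketone | O=C1CC[C@H](O[Si](C)(C)C(C)(C)C)[C@@](C(C)=O)(C)[C@H]1C(=O)OCC | intermediate
13 | C11 ethylene ketal | O1CCOC12CC[C@H](O[Si](C)(C)C(C)(C)C)[C@@](C(C)=O)(C)[C@H]2C(=O)OCC | intermediate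
14 | trans-hydrindane-1,3-dione | O1CCOC12CC[C@H](O[Si](C)(C)C(C)(C)C)[C@@]3(C)[C@H]2C(=O)CC3=O | intermediate
15 | β-chloro-enone | O1CCOC12CC[C@H](O[Si](C)(C)C(C)(C)C)[C@@]3(C)[C@H]2C(Cl)=CC3=O | intermediate
16 | hydroxypyranone | CC(C1OC(O)C(C)=CC1=O)C(=O)OC(C)(C)C | intermediate
17 | acetoxypyranone | CC(C1OC(OC(C)=O)C(C)=CC1=O)C(=O)OC(C)(C)C | intermediate
18 | oxidopyrylium ylide | CC(c1[o+]cc(C)cc1[O-])C(=O)OC(C)(C)C | intermediate
19 | chloro cycloadduct (α-exo; 9-Cl and H-3 β) | O1CCOC12CC[C@H](O[Si](C)(C)C(C)(C)C)[C@@]3(C)[C@H]2[C@]2(Cl)[C@H](C3=O)[C@@H]3O[C@@]2(C(C)C(=O)OC(C)(C)C)C(=O)C=C3C | intermediate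
20 | oxa-bridged bis-enone (C17 epimers) | O1CCOC12CC[C@H](O[Si](C)(C)C(C)(C)C)[C@@]3(C)[C@H]2C2=C(C3=O)[C@@H]3O[C@@]2(C(C)C(=O)OC(C)(C)C)C(=O)C=C3C | intermediate
21 | bis-allylic diol | O1CCOC12CC[C@H](O[Si](C)(C)C(C)(C)C)[C@@]3(C)[C@H]2C2=C([C@@H]3O)[C@@H]3O[C@@]2(C(C)C(=O)OC(C)(C)C)[C@H](O)C=C3C | intermediate
22 | bis(trifluoroacetate) | O1CCOC12CC[C@H](O[Si](C)(C)C(C)(C)C)[C@@]3(C)[C@H]2C2=C([C@@H]3OC(=O)C(F)(F)F)[C@@H]3O[C@@]2(C(C)C(=O)OC(C)(C)C)[C@H](OC(=O)C(F)(F)F)C=C3C | intermediate
23 | lactone trifluoroacetate (C17 epimers) | O1CCOC12CC[C@H](O[Si](C)(C)C(C)(C)C)[C@@]3(C)[C@H]2C2=C([C@@H]3OC(=O)C(F)(F)F)[C@@H]3O[C@]24C(C)C(=O)O[C@H]4C=C3C | intermediate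
24 | cis-fused γ-lactone alcohol | O1CCOC12CC[C@H](O[Si](C)(C)C(C)(C)C)[C@@]3(C)[C@H]2C2=C([C@@H]3O)[C@@H]3O[C@]24[C@@H](C)C(=O)O[C@H]4C=C3C | intermediate
25 | ten-membered 3,9-diketone | O1CCOC12CC[C@H](O[Si](C)(C)C(C)(C)C)[C@@]3(C)[C@H]2C(=O)[C@@]24O[C@H](C(C)=C[C@@H]2OC(=O)[C@@H]4C)C(=O)[C@@H]3O | intermediate
26 | 6-chloro-5(16)-ene diketone | O1CCOC12CC[C@H](O[Si](C)(C)C(C)(C)C)[C@@]3(C)[C@H]2C(=O)[C@@]24O[C@H](C(=C)[C@H](Cl)[C@@H]2OC(=O)[C@@H]4C)C(=O)[C@@H]3O | intermediate
27 | 2,3,9-triol | O1CCOC12CC[C@H](O[Si](C)(C)C(C)(C)C)[C@@]3(C)[C@H]2[C@H](O)[C@@]24O[C@H](C(=C)[C@H](Cl)[C@@H]2OC(=O)[C@@H]4C)[C@@H](O)[C@@H]3O | intermediate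
28 | C11 ketone 2,3,9,14-tetraol | O=C1CC[C@H](O)[C@@]2(C)[C@H]1[C@H](O)[C@@]13O[C@H](C(=C)[C@H](Cl)[C@@H]1OC(=O)[C@@H]3C)[C@@H](O)[C@@H]2O | intermediate
29 | phenylboronate | O=C1CC[C@H](O)[C@@]2(C)[C@H]1[C@H](O)[C@@]13O[C@H](C(=C)[C@H](Cl)[C@@H]1OC(=O)[C@@H]3C)[C@H]4OB(c5ccccc5)O[C@H]24 | intermediate
30 | diacetate phenylboronate | O=C1CC[C@H](OC(C)=O)[C@@]2(C)[C@H]1[C@H](OC(C)=O)[C@@]13O[C@H](C(=C)[C@H](Cl)[C@@H]1OC(=O)[C@@H]3C)[C@H]4OB(c5ccccc5)O[C@H]24 | intermediate
31 | 9,14-diacetate 2,3-diol C11 ketone | O=C1CC[C@H](OC(C)=O)[C@@]2(C)[C@H]1[C@H](OC(C)=O)[C@@]13O[C@H](C(=C)[C@H](Cl)[C@@H]1OC(=O)[C@@H]3C)[C@@H](O)[C@@H]2O | intermediate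
32 | CNP0176535.1 | C=C1CC[C@H](OC(C)=O)[C@@]2(C)[C@H]1[C@H](OC(C)=O)[C@@]13O[C@H](C(=C)[C@H](Cl)[C@@H]1OC(=O)[C@@H]3C)[C@@H](O)[C@@H]2O | target

**Step count**
Total steps: 19. Longest linear sequence: 16 (steps 3, 5–19).

**The three steps most likely to fail**

Step 11 must join two fully substituted carbons (C8 and C9) in an intermolecular cycloaddition, and its facial and exo selectivity are untested. The fallback sets out from 15 and 4 and returns at 20. The C–Cl bond of 15 is reduced with Zn in AcOH to the less hindered ring A-fused cyclopentenone F1. Compound 17 is prepared and isolated separately from 4 (NBS in aqueous THF, then Ac2O). Its ylide is generated thermally in the presence of F1 to give the saturated cycloadduct F2. The C3–C9 bond is then dehydrogenated next to the C2 ketone with IBX, which gives 20.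

Step 13 may suffer from ionisation of the C2 trifluoroacetate, and the ester may participate too slowly. The fallback sets out from 21 and returns at 24. The tert-butyl ester is first cleaved with TMSOTf and 2,6-lutidine to give the dihydroxy acid F3. The lactone is then closed by an intramolecular Mitsunobu reaction (PPh3, DIAD), in which only C7 has a carboxylate placed for backside attack. DBU equilibration at C17 gives 24.

Step 16 may deliver the wrong C3 epimer, because the medium-ring conformation is only predicted. The fallback sets out from 26 and returns at 27. The reduction product is accepted as the 3-epi-triol F4. Its least hindered hydroxyl (C3; C2 is neopentyl and C9 adjoins the quaternary C8) is inverted by a Mitsunobu reaction with 4-nitrobenzoic acid to give the 3-O-(4-nitrobenzoate) F5. Methanolysis with K2CO3 in MeOH gives 27.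

**Further compounds**
F1 | step 11 | ring A-fused cyclopentenone | O1CCOC12CC[C@H](O[Si](C)(C)C(C)(C)C)[C@@]3(C)[C@H]2C=CC3=O
F2 | step 11 | saturated cycloadduct | O1CCOC12CC[C@H](O[Si](C)(C)C(C)(C)C)[C@@]3(C)[C@H]2[C@@H]2[C@H](C3=O)[C@@H]3O[C@@]2(C(C)C(=O)OC(C)(C)C)C(=O)C=C3C
F3 | step 13 | dihydroxy acid | O1CCOC12CC[C@H](O[Si](C)(C)C(C)(C)C)[C@@]3(C)[C@H]2C2=C([C@@H]3O)[C@@H]3O[C@@]2(C(C)C(=O)O)[C@H](O)C=C3C
F4 | step 16 | 3-epi-triol | O1CCOC12CC[C@H](O[Si](C)(C)C(C)(C)C)[C@@]3(C)[C@H]2[C@H](O)[C@@]24O[C@H](C(=C)[C@H](Cl)[C@@H]2OC(=O)[C@@H]4C)[C@H](O)[C@@H]3O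
F5 | step 16 | 3-O-(4-nitrobenzoate) | O1CCOC12CC[C@H](O[Si](C)(C)C(C)(C)C)[C@@]3(C)[C@H]2[C@H](O)[C@@]24O[C@H](C(=C)[C@H](Cl)[C@@H]2OC(=O)[C@@H]4C)[C@@H](OC(=O)c2ccc(cc2)[N+](=O)[O-])[C@@H]3O
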